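**Route outline**

- Retrosynthesis: the C8–O acyl bond is cut first, removing the 2-(hydroxymethyl)acrylate. The C15 alcohol is traced back to an enal. The germacradiene is then folded by re-joining C5 to C10, which turns the ten-membered ring into the trans-fused rings A and B of a eudesmanolide.
- Enabling feature: the C1=C10 and C4=C5 olefins lie 1,5 across the ten-membered ring, with C15 on C4. A C5–C10 bond therefore gives a trans-decalin in which a C15 aldehyde enolate (push at C4) and a C1 mesylate (pull) flank the bond to be broken. Its C6/C7/C11 lactone ring and all fifteen carbons are those of α-santonin.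
- Forward order: the lactone ring and both six-membered rings are bought as α-santonin. C8 is hydroxylated, ring A is re-functionalised to the 1β-mesyloxy-4-formyl pattern, rings A and B are merged into the ten-membered ring by fragmentation, and the acrylate is attached at O8 before the enal is reduced.
- Stereochemistry: C6, C7 and C11 come from santonin. C8 is set by enzymatic C–H hydroxylation with retention. Both olefin geometries follow from the antiperiplanar geometry of the trans-decalin. C1, C4, C5 and C10 are temporary centres.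

Key step: step 15

Remark: eudesmane/germacrane numbering is used throughout (lactone oxygen on C6, lactone carbonyl C12, C13 on C11, C14 on C10, C15 on C4), α/β refer to the decalin with the C10 methyl β, and TBSO is tert-butyldimethylsilyloxy. Aldehyde 19 is drawn as the 4β-formyl epimer expected from syn hydrogen delivery to the α face; the 4α-epimer would serve equally, because C4 becomes trigonal in step 15.

**Steps**

Step 1
Reactants: 1 α-santonin
Product: 2 8α-hydroxy-α-santonin (artemisin)
Conditions: growing whole-cell culture of Absidia coerulea, glucose–peptone medium, air, 28 °C, substrate fed in acetone; chromatographic separation of the 8α-alcohol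
Reagents that add atoms: dioxygen, O=O
Why: Microbial C–H hydroxylation by a cytochrome P450 monooxygenase (hydrogen abstraction, then oxygen rebound) is expected to oxidise the exposed equatorial 8α C–H of ring B with retention, which sets C8, and hydroxylation of santonin-type lactones at unactivated ring positions by fungal cultures is an established biotransformation.

Step 2
Reactants: 2 8α-hydroxy-α-santonin
Product: 3 8α-TBSO-α-santonin
Conditions: TBSCl, imidazole, DMF, rt
Reagents that add atoms: tert-butyldimethylsilyl chloride, CC(C)(C)[Si](C)(C)Cl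
Why: Silylation of an equatorial secondary alcohol under standard conditions that leave the cross-conjugated dienone and the lactone untouched.

Step 3
Reactants: 3 8α-TBSO-α-santonin
Product: 5 8α-TBSO-3-oxo-4βH,5αH,11βH-eudesman-6α,12-olide (equatorial 4α-methyl), via 4β-methyl ketone 4 (not isolated)
Conditions: H2 (1 atm), Pd/C, EtOAc, rt; filter; DBU (0.2 equiv), CH2Cl2, rt
Reagents that add atoms: none
Why: Heterogeneous hydrogenation saturates C1=C2 and then delivers hydrogen to C4=C5 from the α face, opposite the angular 10β-methyl, which sets 5α-H (trans ring fusion), and the axial 4β-methyl formed first is equilibrated through the C3 enolate to the equatorial 4α-methyl.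

Step 4
Reactants: 5 trans-fused 3-ketone
Product: 7 8α-TBSO-3-(trimethylsilyloxy)-4βH,5αH,11βH-eudesm-2-en-6α,12-olide, via lithium enolate 6 (not isolated)
Conditions: LiN(iPr)2 (1.05 equiv), Me3SiCl, THF, −78 °C
Reagents that add atoms: chlorotrimethylsilane, C[Si](C)(C)Cl
Why: Kinetic deprotonation by the hindered amide removes a C2 methylene hydrogen instead of the tertiary C4–H shielded by the angular methyl, the ketone is enolised faster than the less acidic lactone, and O-silylation fixes the C2=C3 regiochemistry.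

Step 5
Reactants: 7 C2=C3 silyl enol ether
Product: 8 8α-TBSO-3-oxo-4βH,5αH,11βH-eudesm-1-en-6α,12-olide
Conditions: Pd(OAc)2 (10 mol %), O2 (1 atm), DMSO, rt
Reagents that add atoms: none
Why: Saegusa–Ito oxidation, in which the palladium enolate formed at C2 loses a C1 hydrogen by β-hydride elimination to give the C1=C2 enone without touching C4.

Step 6
Reactants: 8 1-en-3-one
Product: 9 8α-TBSO-1α,2α-epoxy-3-oxo-4βH,5αH,11βH-eudesman-6α,12-olide
Conditions: 30% H2O2, NaOH (aq, 0.3 equiv), MeOH, 0 °C; work-up at pH 4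
Reagents that add atoms: hydrogen peroxide, OO
Why: Weitz–Scheffer nucleophilic epoxidation in which hydroperoxide adds to C1 from the α face, anti to the 10β-methyl on the neighbouring quaternary carbon, and the enolate closes the oxirane on the same face, so C1 and C2 are set as the 1α,2α-epoxide, while the mildly acidic work-up re-closes any lactone opened by hydroxide.

Step 7
Reactants: 9 1α,2α-epoxy-3-ketone
Product: 11 8α-TBSO-1α-hydroxy-4βH,5αH,11βH-eudesm-2-en-6α,12-olide, via epoxy hydrazone 10 (not isolated)
Conditions: N2H4·H2O (3 equiv), AcOH (cat.), MeOH, 0 °C → rt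
Reagents that add atoms: none
Why: Wharton transposition, in which the hydrazone opens the oxirane and the resulting vinyl diazene loses dinitrogen to leave the C2=C3 olefin and a C1 alcohol whose 1α configuration is that of the untouched C1–O bond of the epoxide.

Step 8
Reactants: 11 1α-hydroxy-2-ene
Product: 12 8α-TBSO-1-oxo-4βH,5αH,11βH-eudesm-2-en-6α,12-olide
Conditions: IBX, DMSO, rt
Reagents that add atoms: none
Why: IBX oxidises the hindered axial allylic alcohol to the enone under neutral conditions that spare the silyl ether, the lactone and the C4 centre.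

Step 9
Reactants: 12 2-en-1-one
Product: 14 8α-TBSO-1-oxo-5αH,11βH-eudesm-3-en-6α,12-olide, via potassium dienolate 13 (not isolated)
Conditions: KOtBu (5 equiv), tBuOH/THF, rt; inverse quench into cold 10% aq AcOH
Reagents that add atoms: none
Why: Deconjugation by kinetic protonation of an extended dienolate, which works here because C10 is quaternary so the only enolisable hydrogen of the enone is the axial γ-H at C4, the dienolate is protonated fastest at the α-carbon C2, and C11 stays in its more stable configuration under the equilibrating alkoxide.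

Step 10
Reactants: 14 3-en-1-one (crude)
Product: 15 8α-TBSO-1β-hydroxy-5αH,11βH-eudesm-3-en-6α,12-olide
Conditions: NaBH4, MeOH/CH2Cl2, −20 °C
Reagents that add atoms: none
Why: Borohydride reduction with axial hydride delivery from the α face, away from the 10β-methyl, gives the equatorial 1β-alcohol (C1 R) and traps the β,γ-enone before it can reconjugate.

Step 11
Reactants: 15 1β-hydroxy-3-ene
Product: 16 8α-TBSO-1β,15-dihydroxy-5αH,11βH-eudesm-3-en-6α,12-olide
Conditions: SeO2 (0.3 equiv), tBuOOH (3 equiv), CH2Cl2, rt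
Reagents that add atoms: selenium dioxide, O=[Se]=O; tert-butyl hydroperoxide, CC(C)(C)OO
Why: Riley allylic oxidation (ene reaction, then 2,3-sigmatropic shift) in which selenium bonds to the less substituted C3 and, of the two allylic positions on the C4 terminus, the (E)-methyl C15 is oxidised in preference to the hindered ring-fusion methine C5, as is usual for methyl-bearing trisubstituted cyclohexenes flanked by a methine.

Step 12
Reactants: 16 1β,15-diol
Product: 17 8α-TBSO-1β-hydroxy-15-oxo-5αH,11βH-eudesm-3-en-6α,12-olide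
Conditions: activated MnO2, CH2Cl2, rt
Reagents that add atoms: none
Why: MnO2 oxidises only the primary allylic alcohol, so the saturated secondary C1 alcohol is kept for sulfonylation.

Step 13
Reactants: 17 1β-hydroxy-3-en-15-al
Product: 18 8α-TBSO-1β-mesyloxy-15-oxo-5αH,11βH-eudesm-3-en-6α,12-olide
Conditions: MsCl, Et3N, CH2Cl2, −20 °C → 0 °C, short reaction time
Reagents that add atoms: methanesulfonyl chloride, CS(=O)(=O)Cl
Why: Sulfene-mediated mesylation occurs at oxygen with retention at C1, and the cold, brief exposure to amine should avoid vinylogous elimination through the γ-hydrogens at C2.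

Step 14
Reactants: 18 1β-mesyloxy-3-en-15-al
Product: 19 8α-TBSO-1β-mesyloxy-15-oxo-4αH,5αH,11βH-eudesman-6α,12-olide (axial 4β-formyl)
Conditions: H2 (1 atm), Pd/C, EtOAc, rt
Reagents that add atoms: none
Why: Chemoselective hydrogenation of the conjugated C3=C4 bond over the aldehyde, with syn delivery of hydrogen to the α face placing the formyl group β at C4, a transient centre whose possible epimerisation is harmless.

Step 15
Reactants: 19 1β-mesyloxy-eudesman-15-al
Product: 21 8α-TBSO-15-oxo-11βH-germacra-1(10)E,4Z-dien-6α,12-olide, via potassium enolate 20 (not isolated)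
Conditions: KN(SiMe3)2 (1.05 equiv), THF, −78 °C → 0 °C
Reagents that add atoms: none
Why: One equivalent of the hindered amide removes the aldehyde α-hydrogen at C4 to give enolate 20, whose C4 electron pair flows into a new C4=C5 π bond while the C5–C10 σ pair becomes the C1=C10 π bond and methanesulfonate leaves C1, a concerted enolate-assisted 1,4-fragmentation of the Grob type. The closest known reaction is the fragmentation of 1-sulfonyloxy-trans-decalin-4-carbaldehyde enolates to (E,E)-cyclodeca-1,5-diene carbaldehydes, a carbon counterpart of the Grob and Wharton fragmentations. No ring is closed by bond formation: the ten-membered carbocycle arises by scission of the bond shared by rings A and B, so the entropic and transannular penalties of a medium-ring cyclisation do not apply, and the lactone ring is carried through unchanged. No stereocentre is created; C1, C4, C5 and C10 become two olefins whose geometry is fixed by the chair trans-decalin, in which C2 is anti to C9 about C1–C10 and C3 is anti to C6 about C4–C5, so both double bonds emerge ring-trans, that is 1(10)E and, with C15 cis to C6, 4Z by the sequence rule. The step must beat E2 elimination, lactone enolisation and enolate alkylation: the equatorial 1β-mesylate is antiperiplanar to C5–C10 and has no antiperiplanar hydrogen, the aldehyde α-hydrogen is far more acidic than the lactone C11–H, intramolecular C- or O-alkylation at C1 would require a bicyclo[2.2.0]hexane or a bridgehead enol ether, and the trans-lactone locks the chair needed for orbital overlap. The base is consumed as potassium methanesulfonate forms, so the enal product is not left in a basic medium.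

Step 16
Reactants: 21 8-O-silyl germacradienal lactone
Product: 22 8α-hydroxy-15-oxo-11βH-germacra-1(10)E,4Z-dien-6α,12-olide
Conditions: HF·pyridine, pyridine, THF, 0 °C → rt
Reagents that add atoms: none
Why: Fluoride-driven cleavage of the secondary silyl ether under buffered acidic conditions, where the enal keeps the C4=C5 olefin electron-poor so that proton-initiated transannular cyclisation of the 1,5-diene is not expected and base-induced lactone migration to O8 is avoided.

Step 17
Reactants: 23 methyl 2-(hydroxymethyl)acrylate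
Product: 24 methyl 2-(TBSO-methyl)acrylate
Conditions: TBSCl, imidazole, CH2Cl2, 0 °C → rt
Reagents that add atoms: tert-butyldimethylsilyl chloride, CC(C)(C)[Si](C)(C)Cl
Why: Routine silylation of a primary allylic alcohol, which blocks self-esterification and oxa-Michael oligomerisation in the later acylation.

Step 18
Reactants: 24 methyl 2-(TBSO-methyl)acrylate
Product: 26 2-(TBSO-methyl)acrylic acid, via lithium carboxylate 25 (not isolated)
Conditions: LiOH·H2O, THF/H2O, 0 °C; then 1 M HCl to pH 4
Reagents that add atoms: lithium hydroxide, [Li+].[OH-]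
Why: Saponification of the methyl ester at 0 °C should outpace conjugate addition of hydroxide to the 2-substituted acrylate, and the primary silyl ether survives the brief, mild acidification.

Step 19
Reactants: 22 8α-hydroxy germacradienal lactone; 26 2-(TBSO-methyl)acrylic acid
Product: 28 8α-[2-(TBSO-methyl)acryloyloxy]-15-oxo-11βH-germacra-1(10)E,4Z-dien-6α,12-olide, via mixed anhydride 27 (not isolated)
Conditions: 2,4,6-trichlorobenzoyl chloride, Et3N, THF, rt; then 22, DMAP, toluene, rt
Reagents that add atoms: none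
Why: Yamaguchi esterification, in which DMAP transfers the acryloyl group from the mixed anhydride (the aroyl carbonyl is shielded by two ortho chlorines) to the secondary 8α-alcohol with retention at C8 under conditions too weakly basic to move the lactone.

Step 20
Reactants: 28 silyl-protected C8 ester
Product: 29 8α-[2-(hydroxymethyl)acryloyloxy]-15-oxo-11βH-germacra-1(10)E,4Z-dien-6α,12-olide
Conditions: HF·pyridine, pyridine, THF, 0 °C
Reagents that add atoms: none
Why: The primary allylic silyl ether is cleaved quickly by buffered fluoride, while the acrylate ester, the lactone and the still electron-poor diene are inert.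

Step 21
Reactants: 29 side-chain alcohol with C15 aldehyde
Product: 30 8α-[2-(hydroxymethyl)acryloyloxy]-15-hydroxy-11βH-germacra-1(10)E,4Z-dien-6α,12-olide (CNP0167163.3)
Conditions: NaBH4, CeCl3·7H2O, MeOH, −78 °C
Reagents that add atoms: none
Why: Luche reduction delivers hydride 1,2 to the enal only, leaving the acrylate ester, the lactone and both olefin geometries untouched, to unveil the C15 allylic alcohol.

**Compound list**

1 | α-santonin, 3-oxo-11βH-eudesma-1,4-dien-6α,12-olide (6βH, 7αH, 10β-methyl, 11α-methyl) | C1C[C@@]3(C)C=CC(=O)C(C)=C3[C@H]2OC(=O)[C@@H](C)[C@H]12 | starting material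
2 | 8α-hydroxy-α-santonin (artemisin) | O[C@H]1C[C@@]3(C)C=CC(=O)C(C)=C3[C@H]2OC(=O)[C@@H](C)[C@H]12 | intermediate
3 | 8α-TBSO-α-santonin | CC(C)(C)[Si](C)(C)O[C@H]1C[C@@]3(C)C=CC(=O)C(C)=C3[C@H]2OC(=O)[C@@H](C)[C@H]12 | intermediate
4 | 8α-TBSO-3-oxo-4αH,5αH,11βH-eudesman-6α,12-olide (axial 4β-methyl) | CC(C)(C)[Si](C)(C)O[C@H]1C[C@@]3(C)CCC(=O)[C@H](C)[C@@H]3[C@H]2OC(=O)[C@@H](C)[C@H]12 | intermediate (not isolated)
5 | 8α-TBSO-3-oxo-4βH,5αH,11βH-eudesman-6α,12-olide (equatorial 4α-methyl, trans-decalin) | CC(C)(C)[Si](C)(C)O[C@H]1C[C@@]3(C)CCC(=O)[C@@H](C)[C@@H]3[C@H]2OC(=O)[C@@H](C)[C@H]12 | intermediate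
6 | lithium C2=C3 enolate of 5 | CC(C)(C)[Si](C)(C)O[C@H]1C[C@@]3(C)CC=C([O-])[C@@H](C)[C@@H]3[C@H]2OC(=O)[C@@H](C)[C@H]12.[Li+] | intermediate (not isolated)
7 | 8α-TBSO-3-(trimethylsilyloxy)-4βH,5αH,11βH-eudesm-2-en-6α,12-olide | CC(C)(C)[Si](C)(C)O[C@H]1C[C@@]3(C)CC=C(O[Si](C)(C)C)[C@@H](C)[C@@H]3[C@H]2OC(=O)[C@@H](C)[C@H]12 | intermediate
8 | 8α-TBSO-3-oxo-4βH,5αH,11βH-eudesm-1-en-6α,12-olide | CC(C)(C)[Si](C)(C)O[C@H]1C[C@@]3(C)C=CC(=O)[C@@H](C)[C@@H]3[C@H]2OC(=O)[C@@H](C)[C@H]12 | intermediate
9 | 8α-TBSO-1α,2α-epoxy-3-oxo-4βH,5αH,11βH-eudesman-6α,12-olide | CC(C)(C)[Si](C)(C)O[C@H]1C[C@@]3(C)[C@H]4O[C@H]4C(=O)[C@@H](C)[C@@H]3[C@H]2OC(=O)[C@@H](C)[C@H]12 | intermediate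
10 | C3 hydrazone of 9 (C=N geometry undefined) | CC(C)(C)[Si](C)(C)O[C@H]1C[C@@]3(C)[C@H]4O[C@H]4C(=NN)[C@@H](C)[C@@H]3[C@H]2OC(=O)[C@@H](C)[C@H]12 | intermediate (not isolated)
11 | 8α-TBSO-1α-hydroxy-4βH,5αH,11βH-eudesm-2-en-6α,12-olide | CC(C)(C)[Si](C)(C)O[C@H]1C[C@@]3(C)[C@@H](O)C=C[C@@H](C)[C@@H]3[C@H]2OC(=O)[C@@H](C)[C@H]12 | intermediate
12 | 8α-TBSO-1-oxo-4βH,5αH,11βH-eudesm-2-en-6α,12-olide | CC(C)(C)[Si](C)(C)O[C@H]1C[C@@]3(C)C(=O)C=C[C@@H](C)[C@@H]3[C@H]2OC(=O)[C@@H](C)[C@H]12 | intermediate
13 | potassium 1-oxido-1,3-dienolate of 12 | CC(C)(C)[Si](C)(C)O[C@H]1C[C@@]3(C)C([O-])=CC=C(C)[C@@H]3[C@H]2OC(=O)[C@@H](C)[C@H]12.[K+] | intermediate (not isolated)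
14 | 8α-TBSO-1-oxo-5αH,11βH-eudesm-3-en-6α,12-olide | CC(C)(C)[Si](C)(C)O[C@H]1C[C@@]3(C)C(=O)CC=C(C)[C@@H]3[C@H]2OC(=O)[C@@H](C)[C@H]12 | intermediate
15 | 8α-TBSO-1β-hydroxy-5αH,11βH-eudesm-3-en-6α,12-olide | CC(C)(C)[Si](C)(C)O[C@H]1C[C@@]3(C)[C@H](O)CC=C(C)[C@@H]3[C@H]2OC(=O)[C@@H](C)[C@H]12 | intermediate
16 | 8α-TBSO-1β,15-dihydroxy-5αH,11βH-eudesm-3-en-6α,12-olide | CC(C)(C)[Si](C)(C)O[C@H]1C[C@@]3(C)[C@H](O)CC=C(CO)[C@@H]3[C@H]2OC(=O)[C@@H](C)[C@H]12 | intermediate
17 | 8α-TBSO-1β-hydroxy-15-oxo-5αH,11βH-eudesm-3-en-6α,12-olide | CC(C)(C)[Si](C)(C)O[C@H]1C[C@@]3(C)[C@H](O)CC=C(C=O)[C@@H]3[C@H]2OC(=O)[C@@H](C)[C@H]12 | intermediate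
18 | 8α-TBSO-1β-mesyloxy-15-oxo-5αH,11βH-eudesm-3-en-6α,12-olide | CC(C)(C)[Si](C)(C)O[C@H]1C[C@@]3(C)[C@H](OS(C)(=O)=O)CC=C(C=O)[C@@H]3[C@H]2OC(=O)[C@@H](C)[C@H]12 | intermediate
19 | 8α-TBSO-1β-mesyloxy-15-oxo-4αH,5αH,11βH-eudesman-6α,12-olide (axial 4β-formyl) | CC(C)(C)[Si](C)(C)O[C@H]1C[C@@]3(C)[C@H](OS(C)(=O)=O)CC[C@H](C=O)[C@@H]3[C@H]2OC(=O)[C@@H](C)[C@H]12 | intermediate
20 | potassium C4=C15 enolate of 19 (enolate geometry undefined) | CC(C)(C)[Si](C)(C)O[C@H]1C[C@@]3(C)[C@H](OS(C)(=O)=O)CCC(=C[O-])[C@@H]3[C@H]2OC(=O)[C@@H](C)[C@H]12.[K+] | intermediate (not isolated)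
21 | 8α-TBSO-15-oxo-11βH-germacra-1(10)E,4Z-dien-6α,12-olide | CC(C)(C)[Si](C)(C)O[C@H]1C/C(C)=C/CC/C(C=O)=C/[C@H]2OC(=O)[C@@H](C)[C@H]12 | intermediate
22 | 8α-hydroxy-15-oxo-11βH-germacra-1(10)E,4Z-dien-6α,12-olide | O[C@H]1C/C(C)=C/CC/C(C=O)=C/[C@H]2OC(=O)[C@@H](C)[C@H]12 | intermediate
23 | methyl 2-(hydroxymethyl)acrylate | C=C(CO)C(=O)OC | starting material
24 | methyl 2-(TBSO-methyl)acrylate | C=C(CO[Si](C)(C)C(C)(C)C)C(=O)OC | intermediate
25 | lithium 2-(TBSO-methyl)acrylate | C=C(CO[Si](C)(C)C(C)(C)C)C(=O)[O-].[Li+] | intermediate (not isolated)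
26 | 2-(TBSO-methyl)acrylic acid | C=C(CO[Si](C)(C)C(C)(C)C)C(=O)O | intermediate
27 | 2-(TBSO-methyl)acrylic 2,4,6-trichlorobenzoic anhydride | C=C(CO[Si](C)(C)C(C)(C)C)C(=O)OC(=O)c1c(Cl)cc(Cl)cc1Cl | intermediate (not isolated)
28 | 8α-[2-(TBSO-methyl)acryloyloxy]-15-oxo-11βH-germacra-1(10)E,4Z-dien-6α,12-olide | C=C(CO[Si](C)(C)C(C)(C)C)C(=O)O[C@H]1C/C(C)=C/CC/C(C=O)=C/[C@H]2OC(=O)[C@@H](C)[C@H]12 | intermediate
29 | 8α-[2-(hydroxymethyl)acryloyloxy]-15-oxo-11βH-germacra-1(10)E,4Z-dien-6α,12-olide | C=C(CO)C(=O)O[C@H]1C/C(C)=C/CC/C(C=O)=C/[C@H]2OC(=O)[C@@H](C)[C@H]12 | intermediate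
30 | 8α-[2-(hydroxymethyl)acryloyloxy]-15-hydroxy-11βH-germacra-1(10)E,4Z-dien-6α,12-olide (CNP0167163.3) | C=C(CO)C(=O)O[C@H]1C/C(C)=C/CC/C(CO)=C/[C@H]2OC(=O)[C@@H](C)[C@H]12 | target

**Step count and risks**

Total step count: 21. Longest linear sequence: 19 steps (from 1 through steps 1–16 and 19–21 to 30).

The three steps most likely to fail:

1. The fragmentation (step 15). The amide base may be diverted to the lactone C11–H, slow fragmentation may let the enolate equilibrate or eliminate, or the enal may degrade if base remains. The fallback releases the enolate without a Brønsted base and sets out from 19. Me3SiOTf and Et3N in CH2Cl2 at 0 °C should convert the aldehyde into the C4=C15 trimethylsilyl enol ether F1. Anhydrous fluoride (tris(dimethylamino)sulfonium difluorotrimethylsilicate, THF, −78 °C → 0 °C) then desilylates it to the tris(dimethylamino)sulfonium enolate F2, a more reactive naked enolate. This should fragment at lower temperature to 21, where the route is rejoined.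

2. The allylic oxidation (step 11). Selenium may attack the ring methylene C2 or the C5 methine, and over-oxidation or selenium retention by the homoallylic alcohol may erode material. The fallback functionalises C15 through an epoxide and sets out from 15. mCPBA (NaHCO3, CH2Cl2, 0 °C) should give the 3α,4α-epoxide F3. Diethylaluminium 2,2,6,6-tetramethylpiperidide (toluene, 0 °C) removes a proton from the C15 methyl and opens it to the 3α-hydroxy-4(15)-ene F4. Ph3SiOReO3 (cat., Et2O, 0 °C) then transposes the allylic alcohol 1,3 to the primary alcohol on the more substituted olefin. The C3 centre is lost in this shift, so the epoxide face is immaterial. The route is rejoined at 16.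

3. The deconjugation (step 9). Protonation of the dienolate at C4 would return conjugated enone, the β,γ-enone may reconjugate before reduction, and quenching lactone enolate may partly epimerise C11. The fallback is the dienol ester route and sets out from 12. Isopropenyl acetate with TsOH (cat.) at reflux should give the 1-acetoxy-1,3-diene F5. NaBH4 in EtOH/THF at 0 °C cleaves the enol ester, the liberated dienol is protonated at C2 to ketone 14 in the flask, and 14 is reduced at once. The route is rejoined at 15 without handling 14.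

**Further compounds**

F1 | step 15 | C4=C15 trimethylsilyl enol ether of 19 (enol ether geometry undefined) | CC(C)(C)[Si](C)(C)O[C@H]1C[C@@]3(C)[C@H](OS(C)(=O)=O)CCC(=CO[Si](C)(C)C)[C@@H]3[C@H]2OC(=O)[C@@H](C)[C@H]12
F2 | step 15 | tris(dimethylamino)sulfonium C4=C15 enolate of 19 (not isolated) | CC(C)(C)[Si](C)(C)O[C@H]1C[C@@]3(C)[C@H](OS(C)(=O)=O)CCC(=C[O-])[C@@H]3[C@H]2OC(=O)[C@@H](C)[C@H]12.CN(C)[S+](N(C)C)N(C)C
F3 | step 11 | 8α-TBSO-1β-hydroxy-3α,4α-epoxy-5αH,11βH-eudesman-6α,12-olide | CC(C)(C)[Si](C)(C)O[C@H]1C[C@@]3(C)[C@H](O)C[C@H]4O[C@@]4(C)[C@@H]3[C@H]2OC(=O)[C@@H](C)[C@H]12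
F4 | step 11 | 8α-TBSO-1β,3α-dihydroxy-5αH,11βH-eudesm-4(15)-en-6α,12-olide | CC(C)(C)[Si](C)(C)O[C@H]1C[C@@]3(C)[C@H](O)C[C@@H](O)C(=C)[C@@H]3[C@H]2OC(=O)[C@@H](C)[C@H]12
F5 | step 9 | 8α-TBSO-1-acetoxy-5αH,11βH-eudesma-1,3-dien-6α,12-olide | CC(C)(C)[Si](C)(C)O[C@H]1C[C@@]3(C)C(OC(C)=O)=CC=C(C)[C@@H]3[C@H]2OC(=O)[C@@H](C)[C@H]12
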